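A small charge of racemization catalyst, 5.0 mM, stands beside 0.50 M of each substrate. For the next flask we must decide whether to cut the free catalyst to 10 mM and leave that charge as it is. That pays if right-handed substrate still leaves mainly by crossing to left-handed substrate, as in a dynamic kinetic resolution, and not by reacting to right-handed product.

the same everywhere: left-handed substrate 0.50 M; right-handed substrate 0.50 M; gas 36 mM (held)
- winter: free catalyst 14 mM; racemization catalyst 5 mM; run made earlier
- summer: free catalyst 22 mM; racemization catalyst 5 mM; run made earlier
- flask: free catalyst 10 mM; racemization catalyst 5.0 mM; time 50 min

- winter (time / min: left-handed substrate / %, right-handed substrate / %): 8.00: 26.9, 44.7; 15.0: 17.2, 35.5; 25.0: 11.6, 25.7; 30.0: 9.6, 20.1; 40.0: 6.2, 14.8; 50.0: 4.0, 9.7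
- summer (time / min: left-handed substrate / %, right-handed substrate / %): 8.00: 22.4, 42.6; 15.0: 12.4, 32.6; 25.0: 7.2, 20.5; 30.0: 4.8, 15.6; 40.0: 2.5, 9.9; 50.0: 1.3, 6.4

(scatter of a reading: 0.5 percentage points)

- free catalyst is single-handed; left-handed substrate and right-handed substrate are mirror images of each other, charged as a racemate, each of them at the stated concentration
- at the start none of the gas is in solution
- an excess is below zero if the other one leads

* part of the left-handed substrate and right-handed substrate charged together that has reacted at 50 min
* excess of left-handed product over right-handed product in the product at 50 min
* excess of right-handed substrate over left-handed substrate among what is left of the two at 50 min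

Let g be right-handed substrate minus left-handed substrate. Between 8.00 min and 15.0 min the winter run loses right-handed substrate at 0.0728 min⁻¹ of the mean g; this reading is our loss constant k, the share of g by which right-handed substrate falls per minute, with crossing and reaction to right-handed product counted together and the scatter of the readings in it. The summer run gives 0.0707 min⁻¹ with 1.57 times the free catalyst, so we read this loss as following g and not the free catalyst.

The forecast gives 81% reacted, a product excess of 7.3% and a substrate excess of 31%, its product excess “assuming no other sinks”. Our reckoning differs there: we take the loss of right-handed substrate to be mainly crossing, expect a product excess far above 7.3%, and charge the flask as planned.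

The flask gives 80.3% reacted, a product excess of 92.1% and a substrate excess of 33.4%, so the forecast's product excess stands 85 percentage points lower.

    coupling partner + free catalyst + left-handed substrate → free catalyst + left-handed product (k = 4.70 L² mol⁻² s⁻¹)
    coupling partner + free catalyst + right-handed substrate → free catalyst + right-handed product (k = 0.120 L² mol⁻² s⁻¹)
    left-handed substrate + racemization catalyst ⇌ right-handed substrate + racemization catalyst, rate k3*[racemization catalyst]*[left-handed substrate] forward; the back reaction follows from the equilibrium constant (k = 0.200 L mol⁻¹ s⁻¹)
    coupling partner ⇌ dormant form (K = 25.0, k = 7.80 × 10⁻⁴ s⁻¹)
    gas ⇌ coupling partner, rate k5*(csat - [coupling partner]) (kL = 0.0520 s⁻¹)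

At 50.0 min this flask has g = 6.6 points, and our estimate of its loss of right-handed substrate per minute is k times that. The neighbouring flask has 0.0085 M of racemization catalyst, 1.70 times this flask's charge. Its left-handed substrate stands at 6.50% against 6.57% here; as a rough estimate, if k rises by that factor and the loss per minute stays the same, the neighbouring flask has g = 3.9 points. It shows 3.5 points, with a substrate excess of 21.3% and a product excess of 93.2%.

The data stem from a simulated flask with made-up constants; noise was put on by code.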